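The easy mistake with this flask was to let the whole catalyst charge work from the first minute, although it starts as precatalyst.

starting material 0.050 M; precatalyst 0.01 mol%

    starting material + enzyme → target + enzyme, rate k1*[starting material]*[enzyme]/(1 + ([starting material]/Km1) + ([starting material]/Ksi1)^2) (Km1 = 0.0568 M, Ksi1 = 46.0 mM, k1 = 7.94 × 10⁵ M⁻¹ h⁻¹)
    precatalyst → enzyme (k2 = 0.0850 h⁻¹)

- the form that holds most of the catalyst when 10% of the starting material are converted (enzyme / precatalyst)
- its share of the catalyst then

I replaced the curve by its mean. Over the first 10% of conversion, up to the point asked about, which I call the mark, the starting material averaged 0.0475 M, and there the rate law gave 13000 h⁻¹, the turnover rate: moles of target made per hour by one mole of enzyme. That mean was safe, for the same law gave 12970 h⁻¹ at the start and 13000 h⁻¹ at the mark.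

Then I climbed the ladder of times. One turnover took 0.277 s. The mark asked for 1000 turnovers per catalyst charged, which is 4.62 min of work for a fully active charge. But the lifetime of the precatalyst was 11.8 h, so the enzyme was still climbing almost straight from zero, and its mean was half of its final amount. The time to the mark was therefore the square root of twice the turnovers times the lifetime over the turnover rate, 1.35 h. The bend of the activation curve adds about 1.91% to that, which makes 1.37 h. That was shorter than the lifetime, so I expected 11.0% of the catalyst as enzyme and 89.0% as precatalyst.

The forecast named precatalyst at 89%, the same share as mine, saying “only about 11% of the precatalyst has activated by then”.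

The flask gave precatalyst at 89.0%, with 11.0% as enzyme. It reached the mark after 1.37 h. The turnover rate of 13000 h⁻¹, applied to that enzyme, came to 0.172 M d⁻¹, and the flask's rate of making target at that moment stood at 0.172 M d⁻¹.

(The numbers of this flask are assumed; the rest is arithmetic.)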